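## Retrosynthetic overview

1. Target 16 ⇒ diol 13. The crowded C5–OH is acetylated last, while the exposed C2–OH is masked for the duration of one flask.
2. 13 ⇒ monocyclic dienol 10. Ring C (bromo-oxane, C7–O–C11) and ring B (bridging oxepane, C8–O–C1) close in one flask: Br+ adds to C10=C11, an oxygen atom is transferred to C1=C2, and the epoxide is opened across the ring with loss of silicon.
3. 10 ⇒ ketone 8. The C5 carbonyl is reduced to the axial alcohol, which is then silylated.
4. 8 ⇒ the C4–C7 bond. This is a chelation-controlled Mukaiyama-type aldol between Birch diene 6 (ring A, from 3-methylanisole) and the α-silyloxy ketone 4.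
5. 4 ⇒ sulcatone by D-proline α-aminoxylation, which sets C8 and is the only external source of chirality. Ring order: A (bought as the arene), then C, then B.

Assumption: bisabolane numbering is used. Ring A is C1–C6, C1 carries CH3-15, C4 carries the chain C7–C11, and CH3-14 sits on C7. In this numbering the target is 1R,2R,4R,5S,7S,8S,10S. "Top face" means the face of ring A that carries the C4 side chain. Dimethyldioxirane is used as its acetone solution, made from acetone and KHSO5.

## Route

Step 1
Reactants: 1 6-methylhept-5-en-2-one (sulcatone, 3 equiv, excess recovered)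
Product: 3 (3S)-3-hydroxy-6-methylhept-5-en-2-one, via aminoxy ketone 2 (not isolated)
Conditions: PhNO (1 equiv, slow addition), D-proline (20 mol%), DMSO, rt; then CuSO4·5H2O (30 mol%), MeOH, 0 °C
Reagents that add atoms: nitrosobenzene, O=Nc1ccccc1
Why: This is a proline-catalysed α-aminoxylation (O-nitroso aldol) through the more substituted E-enamine, in which the carboxylic acid of D-proline steers PhN=O to one enamine face and sets C8 as S, and the copper-catalysed N–O cleavage leaves that centre untouched.

Step 2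
Reactants: 3 (3S)-3-hydroxy-6-methylhept-5-en-2-one
Product: 4 (3S)-6-methyl-3-(triethylsilyloxy)hept-5-en-2-one
Conditions: Et3SiCl, imidazole, CH2Cl2, 0 °C
Reagents that add atoms: chlorotriethylsilane, CC[Si](Cl)(CC)CC
Why: This is a standard O-silylation that stops ketol isomerisation and touches no stereocentre, and Et3Si is small enough to chelate in step 4, inert enough to silence O8 towards Br+, and labile enough to leave in step 7.

Step 3
Reactants: 5 3-methylanisole
Product: 6 1-methoxy-5-methylcyclohexa-1,4-diene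
Conditions: Li, NH3 (l), t-BuOH, THF, −78 to −33 °C
Reagents that add atoms: none
Why: In this Birch reduction both donor-bearing carbons stay sp2, so the 2,5-dihydro product has the enol ether at C4=C5 (nucleophilic C4) and the alkene at C1=C2 where they are needed, and no stereocentre forms.

Step 4
Reactants: 4 (3S)-6-methyl-3-(triethylsilyloxy)hept-5-en-2-one; 6 1-methoxy-5-methylcyclohexa-1,4-diene (2 equiv)
Product: 8 (6S)-6-[(2S,3S)-2-hydroxy-6-methyl-3-(triethylsilyloxy)hept-5-en-2-yl]-3-methylcyclohex-3-en-1-one, via hemiketal 7 (not isolated)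
Conditions: Me2AlCl (2.5 equiv), CH2Cl2, −78 °C, 4 then 6; cold aq. NaHCO3/potassium sodium tartrate
Reagents that add atoms: water, O
Why: This is a chelation-controlled Mukaiyama-type aldol addition in which excess Me2AlCl forms a cationic five-membered chelate of C7=O and O8, the enol ether attacks the face syn to C8–H (Cram chelate, sets 7S), the antiperiplanar open transition state puts ring CH2-3 beside the small CH3-14 and C4–H beside C8 (sets C4), and the O-methyl oxocarbenium ion hydrolyses on quench without moving the β,γ-alkene.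

Step 5
Reactants: 8 (6S)-6-[(2S,3S)-2-hydroxy-6-methyl-3-(triethylsilyloxy)hept-5-en-2-yl]-3-methylcyclohex-3-en-1-one
Product: 9 (1S,6R)-6-[(2S,3S)-2-hydroxy-6-methyl-3-(triethylsilyloxy)hept-5-en-2-yl]-3-methylcyclohex-3-en-1-ol
Conditions: LiBH(s-Bu)3 (L-Selectride, 2.5 equiv), THF, −78 °C; then H2O
Reagents that add atoms: none
Why: The bulky trialkylborohydride attacks this 2-substituted cyclohexanone along the equatorial trajectory, which gives the axial C5–OH cis to the equatorial side chain (5S) faster than enolisation or retro-aldol can occur at −78 °C.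

Step 6
Reactants: 9 (1S,6R)-6-[(2S,3S)-2-hydroxy-6-methyl-3-(triethylsilyloxy)hept-5-en-2-yl]-3-methylcyclohex-3-en-1-ol
Product: 10 (2S,3S)-6-methyl-2-[(1R,6S)-4-methyl-6-(triethylsilyloxy)cyclohex-3-en-1-yl]-3-(triethylsilyloxy)hept-5-en-2-ol
Conditions: Et3SiCl (1.2 equiv), imidazole, DMAP (cat.), DMF, 0 °C to rt
Reagents that add atoms: chlorotriethylsilane, CC[Si](Cl)(CC)CC
Why: This chemoselective silylation takes the secondary C5–OH over the tertiary C7–OH, and the axial non-participating silyloxy group then shields the top face of C1=C2, whereas an axial acetate here would capture C1 as a six-membered acetoxonium ion in step 7.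

Step 7
Reactants: 10 (2S,3S)-6-methyl-2-[(1R,6S)-4-methyl-6-(triethylsilyloxy)cyclohex-3-en-1-yl]-3-(triethylsilyloxy)hept-5-en-2-ol
Product: 13 (1R,2R,4R,5S,7S,8S,10S)-10-bromo-1,8:7,11-diepoxybisabolane-2,5-diol, via bromo-oxane alkene 11 (not isolated), via bromo-oxane epoxide 12 (not isolated)
Conditions: NBS (1.05 equiv), (CF3)2CHOH/CH2Cl2 1:3, 4 Å MS, −20 °C; then dimethyldioxirane (acetone solution, 1.3 equiv), −20 °C; then camphorsulfonic acid (0.2 equiv), −20 °C to rt; then 1 M aq. HCl, THF, rt
Reagents that add atoms: N-bromosuccinimide, O=C1CCC(=O)N1Br; dimethyldioxirane, CC1(C)OO1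
Why: Proposed new method: a one-flask oxidative bis-cyclisation in which (i) reversible bromonium formation funnels Br+ to C10=C11, the only alkene with a low-strain internal trap, and the free C7–OH closes ring C by 6-endo Markovnikov attack at C11 through a chair with the cyclohexenyl group and Br equatorial (sets 10S, while O8 is silenced as its silyl ether and the C1=C2 bromonium has no reachable nucleophile under the axial C5 silyloxy group), (ii) dimethyldioxirane oxidises the one remaining alkene anti to that axial group to give the 1S,2R-epoxide, and (iii) acid in the ionising, non-nucleophilic fluoro-alcohol medium opens the epoxide at tertiary C1 with inversion by the C8 silyl-ether oxygen across the boat of ring A (sets 1R and leaves the 2R hydroxyl) with loss of Et3Si+ to close ring B, after which aqueous acid strips the C5 silyl group; the closest known reaction types are NBS/fluoro-alcohol bromoetherification and bromonium-initiated epoxide cascades, dioxirane epoxidation, and the acid-catalysed transannular opening of α-terpineol oxide to 2-hydroxy-1,8-cineole.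

Step 8
Reactants: 13 (1R,2R,4R,5S,7S,8S,10S)-10-bromo-1,8:7,11-diepoxybisabolane-2,5-diol
Product: 16 (1R,2R,4R,5S,7S,8S,10S)-5-acetoxy-10-bromo-1,8:7,11-diepoxybisabolan-2-ol, via C2 silyl ether 14 (not isolated), via silyl ether acetate 15 (not isolated)
Conditions: Et3SiCl (1.1 equiv), imidazole, CH2Cl2, −20 °C; then Ac2O, Et3N, DMAP, 40 °C; then 1 M aq. HCl, THF, rt
Reagents that add atoms: acetic anhydride, CC(=O)OC(C)=O
Why: This is a transient-protection acylation in which the C2–OH, lying in the open cleft between the two two-carbon bridges, is silylated first, the C5–OH buried under ring C and hydrogen-bonded to O(7,11) is then acetylated under forcing DMAP catalysis, and mild acid removes the silyl ether without changing any stereocentre.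

## Compound list

1 | 6-methylhept-5-en-2-one (sulcatone) | CC(=O)CCC=C(C)C | starting material
2 | (3S)-6-methyl-3-(phenylaminooxy)hept-5-en-2-one | CC(=O)[C@@H](ONc1ccccc1)CC=C(C)C | intermediate
3 | (3S)-3-hydroxy-6-methylhept-5-en-2-one | CC(=O)[C@@H](O)CC=C(C)C | intermediate
4 | (3S)-6-methyl-3-(triethylsilyloxy)hept-5-en-2-one | CC(=O)[C@@H](O[Si](CC)(CC)CC)CC=C(C)C | intermediate
5 | 3-methylanisole | COc1cccc(C)c1 | starting material
6 | 1-methoxy-5-methylcyclohexa-1,4-diene | COC1=CCC=C(C)C1 | intermediate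
7 | (6S)-6-[(2S,3S)-2-hydroxy-6-methyl-3-(triethylsilyloxy)hept-5-en-2-yl]-1-methoxy-3-methylcyclohex-3-en-1-ol (methyl hemiketal of 8, C5 undefined) | COC1(O)CC(C)=CC[C@H]1[C@](C)(O)[C@@H](O[Si](CC)(CC)CC)CC=C(C)C | intermediate
8 | (6S)-6-[(2S,3S)-2-hydroxy-6-methyl-3-(triethylsilyloxy)hept-5-en-2-yl]-3-methylcyclohex-3-en-1-one | O=C1CC(C)=CC[C@H]1[C@](C)(O)[C@@H](O[Si](CC)(CC)CC)CC=C(C)C | intermediate
9 | (1S,6R)-6-[(2S,3S)-2-hydroxy-6-methyl-3-(triethylsilyloxy)hept-5-en-2-yl]-3-methylcyclohex-3-en-1-ol | O[C@H]1CC(C)=CC[C@H]1[C@](C)(O)[C@@H](O[Si](CC)(CC)CC)CC=C(C)C | intermediate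
10 | (2S,3S)-6-methyl-2-[(1R,6S)-4-methyl-6-(triethylsilyloxy)cyclohex-3-en-1-yl]-3-(triethylsilyloxy)hept-5-en-2-ol | CC[Si](CC)(CC)O[C@H]1CC(C)=CC[C@H]1[C@](C)(O)[C@@H](O[Si](CC)(CC)CC)CC=C(C)C | intermediate
11 | (2S,3S,5S)-5-bromo-2,6,6-trimethyl-2-[(1R,6S)-4-methyl-6-(triethylsilyloxy)cyclohex-3-en-1-yl]-3-(triethylsilyloxy)oxane | CC[Si](CC)(CC)O[C@H]1CC(C)=CC[C@H]1[C@]2(C)OC(C)(C)[C@@H](Br)C[C@@H]2O[Si](CC)(CC)CC | intermediate
12 | (1S,2R)-1,2-epoxide of 11 (oxirane anti to the C5 silyloxy group and to the C4 substituent) | CC[Si](CC)(CC)O[C@H]1C[C@]3(C)O[C@@H]3C[C@H]1[C@]2(C)OC(C)(C)[C@@H](Br)C[C@@H]2O[Si](CC)(CC)CC | intermediate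
13 | (1R,2R,4R,5S,7S,8S,10S)-10-bromo-1,8:7,11-diepoxybisabolane-2,5-diol | O[C@H]1C[C@@]2(C)O[C@H]3C[C@H](Br)C(C)(C)O[C@@]3(C)[C@@H]1C[C@H]2O | intermediate
14 | 2-O-triethylsilyl ether of 13 | O[C@H]1C[C@@]2(C)O[C@H]3C[C@H](Br)C(C)(C)O[C@@]3(C)[C@@H]1C[C@H]2O[Si](CC)(CC)CC | intermediate
15 | 5-O-acetyl-2-O-triethylsilyl derivative of 13 | CC(=O)O[C@H]1C[C@@]2(C)O[C@H]3C[C@H](Br)C(C)(C)O[C@@]3(C)[C@@H]1C[C@H]2O[Si](CC)(CC)CC | intermediate
16 | (1R,2R,4R,5S,7S,8S,10S)-5-acetoxy-10-bromo-1,8:7,11-diepoxybisabolan-2-ol | CC(=O)O[C@H]1C[C@@]2(C)O[C@H]3C[C@H](Br)C(C)(C)O[C@@]3(C)[C@@H]1C[C@H]2O | target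

## Step count and risks

Total steps: 8. Longest linear sequence: 7 (steps 1, 2, 4, 5, 6, 7, 8).

**Step 7 is the most likely to fail.** Three things can go wrong.
- 5-exo closure may compete with the 6-endo closure of ring C.
- The seven-membered bridge needs the bulky C4 substituent axial on a boat, so a hydride shift to the C2 ketone or proton loss to an allylic alcohol may be faster than closure.
- The ring C oxygen may take part at C1.

The fallback closes ring B by conjugate addition rather than by epoxide substitution. It sets out from 8 and comes back at 13.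
- NBS in (CF3)2CHOH/CH2Cl2 closes ring C on the ketone to give the bromo-oxane ketone F3.
- Dimethyldioxirane gives the β,γ-epoxy ketone F4.
- Et3N isomerises F4 by E1cB opening to the γ-hydroxy enone F5. Face selectivity without the axial C5 group is only modest, so the C2 epimer is removed here by chromatography.
- Aqueous HF in MeCN frees the C8 hydroxy enone F6.
- Camphorsulfonic acid equilibrates F6 by reversible intramolecular oxa-Michael addition of C8–OH to C1, giving the bridged ketone F7.
- LiBH(s-Bu)3 attacks F7 from the face remote from ring C and gives 13.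

**Step 4 is the second risk.** A ketone is a sluggish acceptor, chelation of a silyl ether may be incomplete, and the dihydroanisole is acid sensitive. The fallback replaces the open Lewis-acid aldol by a closed metal-enolate aldol. It sets out from 6 and comes back at 8.
- NBS in wet THF at −78 °C converts the enol ether into 6-bromo-3-methylcyclohex-3-en-1-one F1.
- SmI2 (2 equiv, THF, −78 °C) reduces F1 to the regiodefined trivalent samarium enolate F2.
- Compound 4 is then added to F2. The oxophilic metal binds the enolate, C7=O and O8 in a chair transition state that places the chelating C8 arm axial and CH3-14 equatorial. This predicts the same 4,7,8 relationship as the main route.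

**Step 8 is the third risk.** Silylation may not discriminate cleanly between C2–OH and C5–OH, and the silyl ether may leak under forcing acylation. The fallback uses selective deacylation instead of selective protection. It sets out from 13 and comes back at 16.
- Exhaustive acetylation (Ac2O, Et3N, DMAP, 40 °C) gives the 2,5-diacetate F8.
- Brief methanolysis (K2CO3, MeOH, 0 °C) removes the exposed C2 acetate and leaves the shielded C5 acetate.

## Further compounds

F1 | step 4 | 6-bromo-3-methylcyclohex-3-en-1-one (racemic) | O=C1CC(C)=CCC1Br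
F2 | step 4 | diiodosamarium 5-methylcyclohexa-1,4-dien-1-olate | CC1=CCC=C(O[Sm](I)I)C1
F3 | step 7 | (6S)-6-[(2S,3S,5S)-5-bromo-2,6,6-trimethyl-3-(triethylsilyloxy)oxan-2-yl]-3-methylcyclohex-3-en-1-one | O=C1CC(C)=CC[C@H]1[C@]2(C)OC(C)(C)[C@@H](Br)C[C@@H]2O[Si](CC)(CC)CC
F4 | step 7 | (1S,2R)-1,2-epoxide of F3 | O=C1C[C@]3(C)O[C@@H]3C[C@H]1[C@]2(C)OC(C)(C)[C@@H](Br)C[C@@H]2O[Si](CC)(CC)CC
F5 | step 7 | (4R,6S)-6-[(2S,3S,5S)-5-bromo-2,6,6-trimethyl-3-(triethylsilyloxy)oxan-2-yl]-4-hydroxy-3-methylcyclohex-2-en-1-one | O=C1C=C(C)[C@H](O)C[C@H]1[C@]2(C)OC(C)(C)[C@@H](Br)C[C@@H]2O[Si](CC)(CC)CC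
F6 | step 7 | (4R,6S)-6-[(2S,3S,5S)-5-bromo-3-hydroxy-2,6,6-trimethyloxan-2-yl]-4-hydroxy-3-methylcyclohex-2-en-1-one | O=C1C=C(C)[C@H](O)C[C@H]1[C@]2(C)OC(C)(C)[C@@H](Br)C[C@@H]2O
F7 | step 7 | (1R,2R,4S,7S,8S,10S)-10-bromo-2-hydroxy-1,8:7,11-diepoxybisabolan-5-one | O=C1C[C@@]2(C)O[C@H]3C[C@H](Br)C(C)(C)O[C@@]3(C)[C@@H]1C[C@H]2O
F8 | step 8 | (1R,2R,4R,5S,7S,8S,10S)-10-bromo-1,8:7,11-diepoxybisabolane-2,5-diyl diacetate | CC(=O)O[C@H]1C[C@@]2(C)O[C@H]3C[C@H](Br)C(C)(C)O[C@@]3(C)[C@@H]1C[C@H]2OC(C)=O
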